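**Retrosynthetic overview**

1. The strategy rests on ring B, the central benzene ring: its C1 carboxyl, C2–OH, C4–O and C6–CH3 form an orsellinate (a folded tetraketide), and the C1 carboxyl is esterified to O‑4 of ring C.
2. Last disconnections: the three benzyl groups (hydrogenolysis) and the aryl ester between the ring A carboxyl and O‑4 of ring B (acid chloride 17 + phenol 10).
3. Ring B is opened at its C1–C6 bond (aldol) to the 3,5,7‑trioxooctanoyl ester 8 of ring C. The chain comes from diketo‑dioxinone 6 through an acylketene trapped by the 4‑OH of benzyl orsellinate 3.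
4. Ring A acid comes from symmetric 5‑methylpyrogallol: formylation, 3,4‑di‑O‑benzylation, 2‑O‑methylation, oxidation.
5. Ring order: rings C and A are bought as arenes; ring B is the only ring formed (step 5).

Key step: step 5

Remark: the target has no stereocentre and no configurationally stable axis, so it is one achiral compound and no stereocontrol is needed; 5‑methylbenzene‑1,2,3‑triol is taken as commercially available.

**Step 1**
Reactants: 1 orsellinic acid; 2 benzyl bromide
Product: 3 benzyl 2,4-dihydroxy-6-methylbenzoate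
Conditions: KHCO3 (1.1 equiv), DMF, rt
Reagents that add atoms: none
Why: Carboxylate SN2 alkylation, in which bicarbonate deprotonates only the carboxylic acid so both phenols stay free, and room temperature avoids decarboxylation of the acid.

**Step 2**
Reactants: 4 2,2,6-trimethyl-4H-1,3-dioxin-4-one
Product: 5 2,2-dimethyl-6-(2-oxopropyl)-4H-1,3-dioxin-4-one
Conditions: 4 (2 equiv), LiHMDS (2 equiv), THF, −78 °C; AcCl (1 equiv), −78 °C; aq. NH4Cl
Reagents that add atoms: acetyl chloride, CC(Cl)=O
Why: Vinylogous Claisen C‑acylation of the lithium dienolate at its exocyclic γ‑carbon, with a second equivalent of dienolate supplied because the more acidic product consumes one.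

**Step 3**
Reactants: 5 2,2-dimethyl-6-(2-oxopropyl)-4H-1,3-dioxin-4-one
Product: 6 6-(2,4-dioxopentyl)-2,2-dimethyl-4H-1,3-dioxin-4-one
Conditions: LDA (2.1 equiv), THF, −78 °C; MeCON(OMe)Me, −78 to −40 °C; 1 M HCl quench
Reagents that add atoms: N-methoxy-N-methylacetamide, CC(=O)N(C)OC
Why: Claisen-type acylation of the dianion of the keto‑dioxinone at its terminal, most nucleophilic carbon, where the chelated tetrahedral adduct of the Weinreb amide prevents over‑addition.

**Step 4**
Reactants: 6 6-(2,4-dioxopentyl)-2,2-dimethyl-4H-1,3-dioxin-4-one; 3 benzyl 2,4-dihydroxy-6-methylbenzoate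
Product: 8 benzyl 2-hydroxy-6-methyl-4-(3,5,7-trioxooctanoyloxy)benzoate, via acylketene 7 (not isolated)
Conditions: 3 (2 equiv), toluene, 110 °C, slow addition of 6, acetone distilled off; crude 8 used directly
Reagents that add atoms: none
Why: Thermal retro‑hetero‑Diels–Alder of the dioxinone releases acetone and acylketene 7, which the non‑chelated 4‑OH of 3 should trap as the aryl β‑keto ester, the 2‑OH being held in a hydrogen bond to the benzyl ester carbonyl.

**Step 5**
Reactants: 8 benzyl 2-hydroxy-6-methyl-4-(3,5,7-trioxooctanoyloxy)benzoate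
Product: 10 benzyl 4-(2,4-dihydroxy-6-methylbenzoyloxy)-2-hydroxy-6-methylbenzoate, via aldol carbinol 9 (not isolated)
Conditions: Et3N (1.5 equiv), AcOH (1.0 equiv), CH2Cl2, 0 °C to rt; then TFA (5 equiv), CH2Cl2, rt
Reagents that add atoms: none
Why: The amine/ammonium acetate buffer enolises the C2 methylene between the aryl ester and the C3 ketone, and this carbon adds to the C7 methyl ketone to form the ring B C1–C6 bond and carbinol 9; acid then dehydrates 9 and the two remaining ketones enolise to the aromatic 2,4‑dihydroxy‑6‑methylbenzoate. The closest known reaction is the biomimetic aldol aromatisation of 3,5,7‑triketo esters to resorcylates. Ring B closes by a 6‑(enolexo)‑exo‑trig aldol addition. No stereocentre remains, since the two centres of 9 are lost on aromatisation. The step needs C2‑to‑C7 aldol closure to beat C6‑to‑C1 Claisen closure and O‑lactonisation to a pyranone (both would expel the ring C phenoxide) as well as C8‑to‑C3 aldol closure. The unhindered methyl ketone is the best electrophile of the chain, the non‑nucleophilic tertiary amine buffer forms only the doubly activated enols and never the C8 enolate, and aromatisation makes the desired closure irreversible.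

**Step 6**
Reactants: 11 5-methylbenzene-1,2,3-triol
Product: 13 2,3,4-trihydroxy-6-methylbenzaldehyde, via aryl iminium chloride 12 (not isolated)
Conditions: POCl3 (1.2 equiv), DMF (3 equiv), MeCN, 0 °C to rt; then H2O, 50 °C
Reagents that add atoms: N,N-dimethylformamide, CN(C)C=O; water, O
Why: Vilsmeier–Haack formylation at one of the two symmetry‑equivalent free ring positions (each ortho to an OH and to the methyl group) gives a single regioisomer after hydrolysis of iminium 12, and any O‑formyl or phosphate esters are cleaved in the same aqueous stage.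

**Step 7**
Reactants: 13 2,3,4-trihydroxy-6-methylbenzaldehyde; 2 benzyl bromide
Product: 14 3,4-bis(benzyloxy)-2-hydroxy-6-methylbenzaldehyde
Conditions: 2 (2.1 equiv), K2CO3 (2.2 equiv), DMF, rt
Reagents that add atoms: none
Why: Williamson etherification takes the 4‑OH (para to the aldehyde, most acidic) and then the 3‑OH, while the 2‑OH is held in a strong hydrogen bond to the aldehyde and should stay free with two equivalents of halide.

**Step 8**
Reactants: 14 3,4-bis(benzyloxy)-2-hydroxy-6-methylbenzaldehyde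
Product: 15 3,4-bis(benzyloxy)-2-methoxy-6-methylbenzaldehyde
Conditions: MeI (3 equiv), K2CO3 (2 equiv), DMF, 50 °C
Reagents that add atoms: iodomethane, CI
Why: Williamson O‑methylation of the only remaining (chelated) phenol under more forcing conditions, with no other acidic site left.

**Step 9**
Reactants: 15 3,4-bis(benzyloxy)-2-methoxy-6-methylbenzaldehyde
Product: 16 3,4-bis(benzyloxy)-2-methoxy-6-methylbenzoic acid
Conditions: NaClO2, NaH2PO4, 2-methyl-2-butene, t-BuOH/H2O, rt
Reagents that add atoms: sodium chlorite, [Na+].[O-]Cl=O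
Why: Pinnick oxidation converts the hindered, electron‑rich aldehyde into the acid without touching the benzyl ethers, and 2‑methyl‑2‑butene removes HOCl before it can chlorinate the ring.

**Step 10**
Reactants: 16 3,4-bis(benzyloxy)-2-methoxy-6-methylbenzoic acid
Product: 17 3,4-bis(benzyloxy)-2-methoxy-6-methylbenzoyl chloride
Conditions: (COCl)2 (1.5 equiv), DMF (cat.), CH2Cl2, 0 °C to rt; evaporate, use crude
Reagents that add atoms: oxalyl chloride, O=C(Cl)C(Cl)=O
Why: Acid chloride formation through the catalytic chloroiminium species proceeds under anhydrous, non‑nucleophilic conditions that leave the aryl benzyl ethers intact.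

**Step 11**
Reactants: 17 3,4-bis(benzyloxy)-2-methoxy-6-methylbenzoyl chloride; 10 benzyl 4-(2,4-dihydroxy-6-methylbenzoyloxy)-2-hydroxy-6-methylbenzoate
Product: 18 benzyl 4-[4-(3,4-bis(benzyloxy)-2-methoxy-6-methylbenzoyloxy)-2-hydroxy-6-methylbenzoyloxy]-2-hydroxy-6-methylbenzoate
Conditions: Et3N (1.5 equiv), DMAP (0.1 equiv), CH2Cl2, 0 °C to rt
Reagents that add atoms: none
Why: Classical depside O‑acylation through the acylpyridinium ion, selective because of the three phenols in 10 only the ring B 4‑OH is not hydrogen‑bonded to an ortho ester carbonyl and is therefore the most acidic and nucleophilic.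

**Step 12**
Reactants: 18 benzyl 4-[4-(3,4-bis(benzyloxy)-2-methoxy-6-methylbenzoyloxy)-2-hydroxy-6-methylbenzoyloxy]-2-hydroxy-6-methylbenzoate
Product: 19 4-[4-(3,4-dihydroxy-2-methoxy-6-methylbenzoyloxy)-2-hydroxy-6-methylbenzoyloxy]-2-hydroxy-6-methylbenzoic acid
Conditions: H2 (1 atm), 10% Pd/C, EtOAc/THF, rt
Reagents that add atoms: none
Why: Catalytic hydrogenolysis cleaves the two aryl benzyl ethers and the benzyl ester in one neutral operation in a non‑nucleophilic solvent, which should leave both aryl ester links untouched.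

**Compound list**

1 | orsellinic acid (2,4-dihydroxy-6-methylbenzoic acid) | Cc1cc(O)cc(O)c1C(=O)O | starting material
2 | benzyl bromide | BrCc1ccccc1 | starting material
3 | benzyl 2,4-dihydroxy-6-methylbenzoate | Cc1cc(O)cc(O)c1C(=O)OCc1ccccc1 | intermediate
4 | 2,2,6-trimethyl-4H-1,3-dioxin-4-one | CC1=CC(=O)OC(C)(C)O1 | starting material
5 | 2,2-dimethyl-6-(2-oxopropyl)-4H-1,3-dioxin-4-one | CC(=O)CC1=CC(=O)OC(C)(C)O1 | intermediate
6 | 6-(2,4-dioxopentyl)-2,2-dimethyl-4H-1,3-dioxin-4-one (keto form drawn) | CC(=O)CC(=O)CC1=CC(=O)OC(C)(C)O1 | intermediate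
7 | 3,5,7-trioxooct-1-en-1-one (acylketene) | CC(=O)CC(=O)CC(=O)C=C=O | intermediate
8 | benzyl 2-hydroxy-6-methyl-4-(3,5,7-trioxooctanoyloxy)benzoate (keto form drawn) | CC(=O)CC(=O)CC(=O)CC(=O)Oc1cc(C)c(C(=O)OCc2ccccc2)c(O)c1 | intermediate
9 | benzyl 2-hydroxy-4-[(2-hydroxy-2-methyl-4,6-dioxocyclohexane-1-carbonyl)oxy]-6-methylbenzoate (mixture of stereoisomers and tautomers) | CC1(O)CC(=O)CC(=O)C1C(=O)Oc1cc(C)c(C(=O)OCc2ccccc2)c(O)c1 | intermediate
10 | benzyl 4-(2,4-dihydroxy-6-methylbenzoyloxy)-2-hydroxy-6-methylbenzoate | Cc1cc(O)cc(O)c1C(=O)Oc1cc(C)c(C(=O)OCc2ccccc2)c(O)c1 | intermediate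
11 | 5-methylbenzene-1,2,3-triol (5-methylpyrogallol) | Cc1cc(O)c(O)c(O)c1 | starting material
12 | N-methyl-N-[(2,3,4-trihydroxy-6-methylphenyl)methylidene]methanaminium chloride | C[N+](C)=Cc1c(C)cc(O)c(O)c1O.[Cl-] | intermediate
13 | 2,3,4-trihydroxy-6-methylbenzaldehyde | Cc1cc(O)c(O)c(O)c1C=O | intermediate
14 | 3,4-bis(benzyloxy)-2-hydroxy-6-methylbenzaldehyde | Cc1cc(OCc2ccccc2)c(OCc2ccccc2)c(O)c1C=O | intermediate
15 | 3,4-bis(benzyloxy)-2-methoxy-6-methylbenzaldehyde | COc1c(C=O)c(C)cc(OCc2ccccc2)c1OCc1ccccc1 | intermediate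
16 | 3,4-bis(benzyloxy)-2-methoxy-6-methylbenzoic acid | COc1c(C(=O)O)c(C)cc(OCc2ccccc2)c1OCc1ccccc1 | intermediate
17 | 3,4-bis(benzyloxy)-2-methoxy-6-methylbenzoyl chloride | COc1c(C(Cl)=O)c(C)cc(OCc2ccccc2)c1OCc1ccccc1 | intermediate
18 | benzyl 4-[4-(3,4-bis(benzyloxy)-2-methoxy-6-methylbenzoyloxy)-2-hydroxy-6-methylbenzoyloxy]-2-hydroxy-6-methylbenzoate | COc1c(C(=O)Oc2cc(C)c(C(=O)Oc3cc(C)c(C(=O)OCc4ccccc4)c(O)c3)c(O)c2)c(C)cc(OCc2ccccc2)c1OCc1ccccc1 | intermediate
19 | 4-[4-(3,4-dihydroxy-2-methoxy-6-methylbenzoyloxy)-2-hydroxy-6-methylbenzoyloxy]-2-hydroxy-6-methylbenzoic acid | COc1c(O)c(O)cc(C)c1C(=O)Oc1cc(C)c(C(=O)Oc2cc(C)c(C(=O)O)c(O)c2)c(O)c1 | target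

**Step count**

Total steps: 12. Longest linear sequence: 7 steps (11 to 19, steps 6–12). The polyketide branch from 4 runs 6 steps (2, 3, 4, 5, 11, 12).

**Steps most likely to fail, with fallbacks**

Step 5. The enolised chain may close onto the activated aryl ester carbonyl instead of the C7 ketone (Claisen closure from C6, or lactonisation through the C5 enol oxygen), which would expel the ring C phenoxide before ring B forms. The fallback sets out from 6 and rejoins at 18. It keeps the polyketide origin of ring B but makes the B–C ester conventionally. Compound 6 is heated in toluene with tert‑butanol, so acylketene 7 is trapped as tert-butyl 3,5,7-trioxooctanoate F1, whose alkoxide is no leaving group. Et3N and then acid aromatise it to tert-butyl 2,4-dihydroxy-6-methylbenzoate F2. F2 is acylated at its non‑chelated 4‑OH with acid chloride 17 (Et3N, DMAP, CH2Cl2) to give tert-butyl 4-[3,4-bis(benzyloxy)-2-methoxy-6-methylbenzoyloxy]-2-hydroxy-6-methylbenzoate F3. TFA in CH2Cl2 removes the tert‑butyl group to give 4-[3,4-bis(benzyloxy)-2-methoxy-6-methylbenzoyloxy]-2-hydroxy-6-methylbenzoic acid F4. F4 is then condensed with the 4‑OH of phenol 3 under classical depside conditions (TFAA, toluene, rt) to give 18.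

Step 4. The ketene may be captured intramolecularly by the enol oxygen of its own diketone chain (pyranone formation) faster than the weakly nucleophilic phenol attacks, and some double acylation of 3 is possible. The fallback sets out from 3 and comes back at 8. It masks the 5,7‑dione as an isoxazole, so the ketene carries no internal nucleophile. Commercial (3‑methylisoxazol‑5‑yl)acetic acid is condensed with Meldrum's acid (DCC, DMAP, CH2Cl2) to 5-[1-hydroxy-2-(3-methylisoxazol-5-yl)ethylidene]-2,2-dimethyl-1,3-dioxane-4,6-dione F5. Heating F5 with 3 in toluene at 80–100 °C should give benzyl 2-hydroxy-6-methyl-4-[4-(3-methylisoxazol-5-yl)-3-oxobutanoyloxy]benzoate F6. Mo(CO)6 in wet MeCN cleaves the N–O bond to the enaminone benzyl 4-[(6Z)-7-amino-3,5-dioxooct-6-enoyloxy]-2-hydroxy-6-methylbenzoate F7. Brief treatment with 1 M HCl in THF hydrolyses F7 to 8.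

Step 7. Control by stoichiometry may break down, with alkylation of the chelated 2‑OH or incomplete reaction at the flanked 3‑OH giving mixtures of benzyl ethers. The fallback sets out from 13 and comes back at 14. It over‑protects and then deprotects selectively. Exhaustive benzylation of 13 (2 in excess, K2CO3, DMF, 60 °C) gives 2,3,4-tris(benzyloxy)-6-methylbenzaldehyde F8. MgBr2·OEt2 in toluene/Et2O at reflux then removes only the benzyl ether ortho to the aldehyde by chelation, giving 14.

**Further compounds**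

F1 | step 5 | tert-butyl 3,5,7-trioxooctanoate | CC(=O)CC(=O)CC(=O)CC(=O)OC(C)(C)C
F2 | step 5 | tert-butyl 2,4-dihydroxy-6-methylbenzoate | Cc1cc(O)cc(O)c1C(=O)OC(C)(C)C
F3 | step 5 | tert-butyl 4-[3,4-bis(benzyloxy)-2-methoxy-6-methylbenzoyloxy]-2-hydroxy-6-methylbenzoate | COc1c(C(=O)Oc2cc(C)c(C(=O)OC(C)(C)C)c(O)c2)c(C)cc(OCc2ccccc2)c1OCc1ccccc1
F4 | step 5 | 4-[3,4-bis(benzyloxy)-2-methoxy-6-methylbenzoyloxy]-2-hydroxy-6-methylbenzoic acid | COc1c(C(=O)Oc2cc(C)c(C(=O)O)c(O)c2)c(C)cc(OCc2ccccc2)c1OCc1ccccc1
F5 | step 4 | 5-[1-hydroxy-2-(3-methylisoxazol-5-yl)ethylidene]-2,2-dimethyl-1,3-dioxane-4,6-dione | Cc1cc(CC(O)=C2C(=O)OC(C)(C)OC2=O)on1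
F6 | step 4 | benzyl 2-hydroxy-6-methyl-4-[4-(3-methylisoxazol-5-yl)-3-oxobutanoyloxy]benzoate | Cc1cc(CC(=O)CC(=O)Oc2cc(C)c(C(=O)OCc3ccccc3)c(O)c2)on1
F7 | step 4 | benzyl 4-[(6Z)-7-amino-3,5-dioxooct-6-enoyloxy]-2-hydroxy-6-methylbenzoate | C/C(N)=C/C(=O)CC(=O)CC(=O)Oc1cc(C)c(C(=O)OCc2ccccc2)c(O)c1
F8 | step 7 | 2,3,4-tris(benzyloxy)-6-methylbenzaldehyde | Cc1cc(OCc2ccccc2)c(OCc2ccccc2)c(OCc2ccccc2)c1C=O
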